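A flask charged with 5.0 mM of starting material looks nearly the same as one charged with 20 mM, yet I expect the two to end apart.

    gas phase ⇌ dissolved gas, rate k1*(csat - [dissolved gas]) (k1 = 0.0453 /min, csat = 9.9 mM)
    starting material + dissolved gas → target (k2 = 79.6 /M/min)
    starting material + target → side product (k3 = 1.40 /M/min)
    dissolved gas + target → over-reaction product (k4 = 0.121 /M/min)
    target ⇌ isomer of the product (K5 = 0.19, k5 = 0.0124 /min)

starting material 20 mM; gas phase 9.9 mM (held); time 4.0 h

- a species is counted by the starting material in it: one side product counts as two
- at the start none of the gas is dissolved
- run time (flask): 4.0 h

* the target standing at 4.0 h, as a percentage of the starting material charged
* concentration of dissolved gas in solution at 1.0 h, in percent of saturation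
* the change that raises the amount of target at 4.0 h, in percent of the starting material charged most ("none" if none brings more than 2 percentage points) (spring / dusk / none)
* amount of target at 4.0 h, in percent of the starting material charged, after dusk

I turn the constants into times at the charged amounts. Dissolved gas has a half-life of 0.44 min against the charged starting material, shorter than the 22.1 min of transfer, so I take transfer as the rate-limiting step while starting material stands, with an empty-solution supply of 0.448 mM/min. Delivering the charge at that supply takes 44.6 min, while target lives 35.7 min against the charged starting material. The quotient is 1.25. I carry it as the race number, feed time divided by that life of target, and it goes with the square of the charge.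

For a small race number, the overlap of falling starting material and rising target loses about the race number divided by 3. To keep the loss below the charge, I divide by the race number plus 3 instead. The 20 mM flask then puts 29.4% into side product. The 5.0 mM flask has a race number of 0.0780, and I expect 2.54% there, since its target is made with far less starting material around it.

Target and isomer relax in 0.149 h, short against the run, so target keeps 84.0% of their pool. At saturation, over-reaction wears target with a time of 13.9 h. From the end of the feed this gives 48.7% of target, and dissolved gas at 50.2% of saturation. Either doubling brings the race number to 0.625, but dusk also shortens the wear time. I get 55.9% for spring and 44.9% for dusk, so I choose spring.

The forecast says 52%, 48%, spring and 48%. Its two target figures lie above mine and its saturation below mine, with the same choice: “doubling saturation also doubles the dissolved gas driving over-reaction and so ends lower”.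

The flask gives 50.3% of target and 55.3% of saturation, and spring is the best change at 4.7 percentage points, against −4 points for dusk, which ends at 46.3%. Side product in the 20 mM flask stands at 28.5% at 4.00 h, where its race number of 1.25 gave me 29.4%. The 5.0 mM neighbour, with a race number of 0.0780 and a reckoned 2.54%, ends with 4.46% of side product and 65.2% of target.

The constants used here were set for the occasion; the run is a simulation.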